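**Retrosynthetic overview** (isochromene numbering C1–C8a for the bicycle, C1'–C7' for the side chain)
1. Target ⇐ C1-hydroxy-3,6-diketone (global desilylation, then the C1 hydroxyl closes onto the C3 ketone and dehydrates: pyran ring formed last) ⇐ bis-allylic diol (double oxidation).
2. Carbocycle ⇐ ring-closing metathesis (C4a=C5) of an acyclic triene: carbocycle formed first.
3. Key C3–C4 bond: intermolecular Nozaki–Hiyama carbonyl allylation of the side-chain enal by the core 2-substituted allylic chloride.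
4. Core chloride ⇐ Evans syn-aldol (C8–C8a); side-chain enal ⇐ Brown anti-crotylation (C4'–C5'); both on the same aldehyde, (R)-2-methyl-2-silyloxy-3-(PMB-oxy)propanal.
5. That aldehyde ⇐ Sharpless epoxidation of methallyl alcohol (sets C7 and C3').

Assumption: metal or boron alkoxides that are only the pre-work-up form of a product are not numbered separately; C3 and C6 carbinol centres that are later oxidised are carried as epimer mixtures.

**Step 1**
Reactants: 1 2-methylprop-2-en-1-ol (methallyl alcohol)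
Product: 2 [(2S)-2-methyloxiran-2-yl]methanol ((S)-2-methylglycidol)
Conditions: Ti(OiPr)4 (5 mol %), L-(+)-diethyl tartrate (6 mol %), t-BuOOH, 4 Å MS, CH2Cl2, −20 °C
Reagents that add atoms: tert-butyl hydroperoxide, CC(C)(C)OO
Why: Sharpless asymmetric epoxidation; the L-(+)-tartrate titanium catalyst delivers oxygen to one enantioface and sets the quaternary centre that becomes C7 and C3'.

**Step 2**
Reactants: 2 (S)-2-methylglycidol
Product: 3 (2S)-3-[(4-methoxybenzyl)oxy]-2-methylpropane-1,2-diol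
Conditions: 4-MeOC6H4CH2OH (5 equiv), NaH (0.3 equiv), DMF, 70 °C
Reagents that add atoms: 4-methoxybenzyl alcohol, COc1ccc(CO)cc1
Why: alkoxide SN2 opening of the epoxide at its unhindered CH2, so the C–O bond at the quaternary centre is never broken (retention).

**Step 3**
Reactants: 3 diol
Product: 4 (2R)-1-[(4-methoxybenzyl)oxy]-2-methyl-2,3-bis[(triethylsilyl)oxy]propane
Conditions: Et3SiOTf (2.4 equiv), 2,6-lutidine, CH2Cl2, −78 → 0 °C
Reagents that add atoms: triethylsilyl trifluoromethanesulfonate, CC[Si](CC)(CC)OS(=O)(=O)C(F)(F)F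
Why: silyl triflate silylation caps both the primary and the hindered tertiary hydroxyl.

**Step 4**
Reactants: 4 bis-silyl ether
Product: 5 (2R)-3-[(4-methoxybenzyl)oxy]-2-methyl-2-[(triethylsilyl)oxy]propanal
Conditions: (COCl)2, DMSO, CH2Cl2, −78 → −40 °C; Et3N, −78 °C → rt
Reagents that add atoms: none
Why: Swern oxidation in which the activated sulfonium cleaves only the unhindered primary triethylsilyl ether and oxidises it in situ; the aldehyde is non-enolisable.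

**Step 5**
Reactants: 6 3-methylbut-3-enoic acid; 7 (4R)-4-benzyl-1,3-oxazolidin-2-one
Product: 9 (4R)-4-benzyl-3-(3-methylbut-3-enoyl)-1,3-oxazolidin-2-one, via mixed pivalic anhydride 8 (not isolated)
Conditions: t-BuCOCl, Et3N, THF, −20 °C; then 7, LiCl, −20 °C → rt
Reagents that add atoms: none
Why: N-acylation of the oxazolidinone through the mixed anhydride, mild enough to keep the β,γ-double bond in place.

**Step 6**
Reactants: 9 imide; 5 aldehyde
Product: 11 (4R)-4-benzyl-3-[(2R,3R,4R)-3-hydroxy-5-[(4-methoxybenzyl)oxy]-4-methyl-2-(prop-1-en-2-yl)-4-[(triethylsilyl)oxy]pentanoyl]-1,3-oxazolidin-2-one, via dibutylboron Z-dienolate 10 (not isolated)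
Conditions: n-Bu2BOTf, i-Pr2NEt, CH2Cl2, −78 → 0 °C; 5, −78 → 0 °C; then pH 7 buffer (NaH2PO4/Na2HPO4), MeOH, H2O2, 0 °C
Reagents that add atoms: none
Why: Evans syn-aldol through a Zimmerman–Traxler chair of the Z boron enolate; the (R)-benzyl auxiliary sets C8a and C8 (syn) and overrides the weak bias of the α-quaternary aldehyde.

**Step 7**
Reactants: 11 aldol adduct
Product: 12 (4R)-4-benzyl-3-[(2R,3R,4R)-5-[(4-methoxybenzyl)oxy]-4-methyl-2-(prop-1-en-2-yl)-3,4-bis[(triethylsilyl)oxy]pentanoyl]-1,3-oxazolidin-2-one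
Conditions: Et3SiOTf, 2,6-lutidine, CH2Cl2, −78 °C
Reagents that add atoms: triethylsilyl trifluoromethanesulfonate, CC[Si](CC)(CC)OS(=O)(=O)C(F)(F)F
Why: silylation of the hindered secondary carbinol blocks retro-aldol cleavage before the auxiliary is removed.

**Step 8**
Reactants: 12 silylated imide
Product: 13 (2S,3R,4R)-5-[(4-methoxybenzyl)oxy]-4-methyl-2-(prop-1-en-2-yl)-3,4-bis[(triethylsilyl)oxy]pentan-1-ol
Conditions: LiBH4, MeOH (1 equiv), THF, 0 °C
Reagents that add atoms: none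
Why: reductive cleavage of the N-acyl oxazolidinone gives the C1 carbinol without touching C8a.

**Step 9**
Reactants: 13 primary alcohol
Product: 14 tert-butyl{[(2S,3R,4R)-5-[(4-methoxybenzyl)oxy]-4-methyl-2-(prop-1-en-2-yl)-3,4-bis[(triethylsilyl)oxy]pentyl]oxy}dimethylsilane
Conditions: t-BuMe2SiCl, imidazole, DMF, rt
Reagents that add atoms: tert-butyldimethylsilyl chloride, CC(C)(C)[Si](C)(C)Cl
Why: standard silylation masks the future pyran oxygen (C1–O) until the last step.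

**Step 10**
Reactants: 14 PMB ether
Product: 15 (2R,3R,4S)-4-{[(tert-butyldimethylsilyl)oxy]methyl}-2,5-dimethyl-2,3-bis[(triethylsilyl)oxy]hex-5-en-1-ol
Conditions: DDQ, CH2Cl2/pH 7 buffer (NaH2PO4/Na2HPO4), 0 °C
Reagents that add atoms: none
Why: oxidative cleavage of the electron-rich PMB ether; silyl ethers and the alkene survive under buffered conditions.

**Step 11**
Reactants: 15 primary alcohol
Product: 16 (2S,3R,4S)-4-{[(tert-butyldimethylsilyl)oxy]methyl}-2,5-dimethyl-2,3-bis[(triethylsilyl)oxy]hex-5-enal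
Conditions: Dess–Martin periodinane, pyridine, CH2Cl2, 0 °C → rt
Reagents that add atoms: none
Why: Dess–Martin oxidation to a non-enolisable α-quaternary aldehyde (C6).

**Step 12**
Reactants: 16 aldehyde
Product: 17 (4R,5R,6S)-6-{[(tert-butyldimethylsilyl)oxy]methyl}-4,7-dimethyl-4,5-bis[(triethylsilyl)oxy]octa-1,7-dien-3-ol (mixture of C3 epimers)
Conditions: CH2=CHMgBr, THF, −78 °C; aq. NH4Cl at −78 °C
Reagents that add atoms: vinylmagnesium bromide, C=C[Mg]Br
Why: Grignard 1,2-addition brings in C5; the new carbinol centre (C6) is unselective and is later oxidised to the ketone, and the cold quench prevents silyl migration.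

**Step 13**
Reactants: 17 dienol
Product: 18 (4R,5R,6S)-6-{[(tert-butyldimethylsilyl)oxy]methyl}-7-(chloromethyl)-4-methyl-4,5-bis[(triethylsilyl)oxy]octa-1,7-dien-3-ol (mixture of C3 epimers)
Conditions: Ca(OCl)2, CO2 (solid), CH2Cl2/H2O, 0 °C
Reagents that add atoms: hypochlorous acid, OCl (generated from calcium hypochlorite, [Ca+2].[O-]Cl.[O-]Cl)
Why: ene-type allylic chlorination with double-bond shift, selective for the electron-rich 1,1-disubstituted alkene over the deactivated monosubstituted vinyl carbinol.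

**Step 14**
Reactants: 5 aldehyde
Product: 19 (2R,3R,4R)-1-[(4-methoxybenzyl)oxy]-2,4-dimethyl-2-[(triethylsilyl)oxy]hex-5-en-3-ol
Conditions: trans-2-butene, n-BuLi, KOt-Bu, THF, −78 → −45 °C; (+)-Ipc2BOMe, −78 °C; BF3·OEt2; 5, −78 °C; then NaOH, H2O2, 0 °C → rt
Reagents that add atoms: trans-2-butene, C/C=C/C (transferred as the (E)-crotylborane)
Why: Brown crotylation (carbonyl allylation) through a chair transition state; the E-crotyl geometry gives the anti relationship and the Ipc groups of the (−)-α-pinene series direct attack to the Re face, setting C4'(R) and C5'(R).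

**Step 15**
Reactants: 19 homoallylic alcohol
Product: 20 (3R,4R,5R)-6-[(4-methoxybenzyl)oxy]-3,5-dimethyl-4,5-bis[(triethylsilyl)oxy]hex-1-ene
Conditions: Et3SiOTf, 2,6-lutidine, CH2Cl2, −78 °C
Reagents that add atoms: triethylsilyl trifluoromethanesulfonate, CC[Si](CC)(CC)OS(=O)(=O)C(F)(F)F
Why: silylation of the secondary carbinol; any tertiary-to-secondary silyl shift during the previous work-up converges on the same bis-silyl ether.

**Step 16**
Reactants: 20 alkene PMB ether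
Product: 21 (2R,3R,4R)-2,4-dimethyl-2,3-bis[(triethylsilyl)oxy]hexan-1-ol
Conditions: H2 (1 atm), Pd(OH)2/C, EtOAc, rt
Reagents that add atoms: none
Why: heterogeneous hydrogenation turns the vinyl group into the ethyl terminus and hydrogenolyses the benzylic PMB ether in the same operation without touching a stereocentre.

**Step 17**
Reactants: 21 primary alcohol
Product: 22 (2S,3R,4R)-2,4-dimethyl-2,3-bis[(triethylsilyl)oxy]hexanal
Conditions: Dess–Martin periodinane, pyridine, CH2Cl2, 0 °C → rt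
Reagents that add atoms: none
Why: Dess–Martin oxidation to a non-enolisable aldehyde (C2').

**Step 18**
Reactants: 22 aldehyde
Product: 23 ethyl (2E,4R,5R,6R)-4,6-dimethyl-4,5-bis[(triethylsilyl)oxy]oct-2-enoate
Conditions: (EtO)2P(O)CH2CO2Et, NaH, THF, 0 °C → rt
Reagents that add atoms: triethyl phosphonoacetate, CCOC(=O)CP(=O)(OCC)OCC
Why: Horner–Wadsworth–Emmons olefination gives the E-alkene (C1'=C2') even with a hindered aldehyde.

**Step 19**
Reactants: 23 enoate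
Product: 24 (2E,4R,5R,6R)-4,6-dimethyl-4,5-bis[(triethylsilyl)oxy]oct-2-en-1-ol
Conditions: i-Bu2AlH, CH2Cl2, −78 °C; aq. potassium sodium tartrate (KNaC4H4O6)
Reagents that add atoms: none
Why: 1,2-reduction of the unsaturated ester to the allylic alcohol.

**Step 20**
Reactants: 24 allylic alcohol
Product: 25 (2E,4R,5R,6R)-4,6-dimethyl-4,5-bis[(triethylsilyl)oxy]oct-2-enal
Conditions: MnO2, CH2Cl2, rt
Reagents that add atoms: none
Why: allylic oxidation with MnO2 gives the E-enal without isomerisation.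

**Step 21**
Reactants: 18 allylic chloride; 25 enal
Product: 27 (4R,5R,6S,10E,12R,13R,14R)-6-{[(tert-butyldimethylsilyl)oxy]methyl}-4,12,14-trimethyl-7-methylidene-4,5,12,13-tetrakis[(triethylsilyl)oxy]hexadeca-1,10-diene-3,9-diol (epimer mixture at C3 and C9), via allylchromium dichloride 26 (not isolated)
Conditions: CrCl2 (6 equiv), LiI (cat.), THF/DMF, 0 °C → rt
Reagents that add atoms: none
Why: Nozaki–Hiyama carbonyl allylation; the allylchromium adds 1,2 to the enal through a six-membered transition state, tolerates the free hydroxyl, and the 2-substituted allyl unit has two equivalent CH2 termini so there is no regiochemical issue (the new C3 carbinol is oxidised later).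

**Step 22**
Reactants: 27 triene diol
Product: 28 (4S,5R,6R)-4-{[(tert-butyldimethylsilyl)oxy]methyl}-3-[(3E,5R,6R,7R)-2-hydroxy-5,7-dimethyl-5,6-bis[(triethylsilyl)oxy]non-3-en-1-yl]-6-methyl-5,6-bis[(triethylsilyl)oxy]cyclohex-2-en-1-ol (epimer mixture at both carbinol carbons)
Conditions: second-generation Grubbs catalyst RuCl2(=CHPh)(PCy3)(H2IMes) (5 mol %), CH2Cl2, 40 °C
Reagents that add atoms: none
Why: ring-closing metathesis starts at the monosubstituted vinyl carbinol and closes the only feasible ring (six-membered, C4a=C5), leaving the hindered side-chain E-alkene alone.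

**Step 23**
Reactants: 28 cyclohexenol diol
Product: 29 (4S,5R,6S)-4-{[(tert-butyldimethylsilyl)oxy]methyl}-3-[(3E,5R,6R,7R)-5,7-dimethyl-2-oxo-5,6-bis[(triethylsilyl)oxy]non-3-en-1-yl]-6-methyl-5,6-bis[(triethylsilyl)oxy]cyclohex-2-en-1-one
Conditions: Dess–Martin periodinane (3 equiv), pyridine, CH2Cl2, 0 °C → rt
Reagents that add atoms: none
Why: Dess–Martin oxidation of both secondary allylic alcohols erases the two stereorandom centres and gives the C3 and C6 ketones under buffered, non-epimerising conditions.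

**Step 24**
Reactants: 29 silylated enedione
Product: 32 (7S,8R,8aS)-3-[(1E,3R,4R,5R)-3,4-dihydroxy-3,5-dimethylhept-1-en-1-yl]-7,8-dihydroxy-7-methyl-8,8a-dihydro-1H-isochromen-6(7H)-one (target), via desilylated hydroxy enedione 30 (not isolated), via cyclic hemiketal 31 (not isolated)
Conditions: HF·pyridine, pyridine, THF, 0 °C → rt
Reagents that add atoms: none
Why: global desilylation frees the C1 hydroxyl, which adds to the C3 ketone (six-membered hemiketal) and dehydrates under the mildly acidic conditions to the fully conjugated dienol ether (vinylogous ester), the thermodynamic sink; no stereocentre is touched.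

**Compound list**
1 | 2-methylprop-2-en-1-ol (methallyl alcohol) | CC(=C)CO | starting material
2 | [(2S)-2-methyloxiran-2-yl]methanol | C[C@]1(CO)CO1 | intermediate
3 | (2S)-3-[(4-methoxybenzyl)oxy]-2-methylpropane-1,2-diol | C[C@](O)(CO)COCc1ccc(OC)cc1 | intermediate
4 | (2R)-1-[(4-methoxybenzyl)oxy]-2-methyl-2,3-bis[(triethylsilyl)oxy]propane | C[C@](O[Si](CC)(CC)CC)(CO[Si](CC)(CC)CC)COCc1ccc(OC)cc1 | intermediate
5 | (2R)-3-[(4-methoxybenzyl)oxy]-2-methyl-2-[(triethylsilyl)oxy]propanal | C[C@](O[Si](CC)(CC)CC)(C=O)COCc1ccc(OC)cc1 | intermediate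
6 | 3-methylbut-3-enoic acid | CC(=C)CC(=O)O | starting material
7 | (4R)-4-benzyl-1,3-oxazolidin-2-one | O=C1N[C@H](Cc2ccccc2)CO1 | starting material
8 | 3-methylbut-3-enoic pivalic anhydride | CC(=C)CC(=O)OC(=O)C(C)(C)C | intermediate (not isolated)
9 | (4R)-4-benzyl-3-(3-methylbut-3-enoyl)-1,3-oxazolidin-2-one | CC(=C)CC(=O)N1[C@H](Cc2ccccc2)COC1=O | intermediate
10 | (4R)-4-benzyl-3-[(1Z)-1-[(dibutylboranyl)oxy]-3-methylbuta-1,3-dien-1-yl]-1,3-oxazolidin-2-one | CC(=C)/C=C(\OB(CCCC)CCCC)N1[C@H](Cc2ccccc2)COC1=O | intermediate (not isolated)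
11 | (4R)-4-benzyl-3-[(2R,3R,4R)-3-hydroxy-5-[(4-methoxybenzyl)oxy]-4-methyl-2-(prop-1-en-2-yl)-4-[(triethylsilyl)oxy]pentanoyl]-1,3-oxazolidin-2-one | O=C(N1[C@H](Cc2ccccc2)COC1=O)[C@H](C(C)=C)[C@@H](O)[C@](C)(O[Si](CC)(CC)CC)COCc1ccc(OC)cc1 | intermediate
12 | (4R)-4-benzyl-3-[(2R,3R,4R)-5-[(4-methoxybenzyl)oxy]-4-methyl-2-(prop-1-en-2-yl)-3,4-bis[(triethylsilyl)oxy]pentanoyl]-1,3-oxazolidin-2-one | O=C(N1[C@H](Cc2ccccc2)COC1=O)[C@H](C(C)=C)[C@@H](O[Si](CC)(CC)CC)[C@](C)(O[Si](CC)(CC)CC)COCc1ccc(OC)cc1 | intermediate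
13 | (2S,3R,4R)-5-[(4-methoxybenzyl)oxy]-4-methyl-2-(prop-1-en-2-yl)-3,4-bis[(triethylsilyl)oxy]pentan-1-ol | OC[C@H](C(C)=C)[C@@H](O[Si](CC)(CC)CC)[C@](C)(O[Si](CC)(CC)CC)COCc1ccc(OC)cc1 | intermediate
14 | tert-butyl{[(2S,3R,4R)-5-[(4-methoxybenzyl)oxy]-4-methyl-2-(prop-1-en-2-yl)-3,4-bis[(triethylsilyl)oxy]pentyl]oxy}dimethylsilane | CC(C)(C)[Si](C)(C)OC[C@H](C(C)=C)[C@@H](O[Si](CC)(CC)CC)[C@](C)(O[Si](CC)(CC)CC)COCc1ccc(OC)cc1 | intermediate
15 | (2R,3R,4S)-4-{[(tert-butyldimethylsilyl)oxy]methyl}-2,5-dimethyl-2,3-bis[(triethylsilyl)oxy]hex-5-en-1-ol | CC(C)(C)[Si](C)(C)OC[C@H](C(C)=C)[C@@H](O[Si](CC)(CC)CC)[C@](C)(O[Si](CC)(CC)CC)CO | intermediate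
16 | (2S,3R,4S)-4-{[(tert-butyldimethylsilyl)oxy]methyl}-2,5-dimethyl-2,3-bis[(triethylsilyl)oxy]hex-5-enal | CC(C)(C)[Si](C)(C)OC[C@H](C(C)=C)[C@@H](O[Si](CC)(CC)CC)[C@](C)(O[Si](CC)(CC)CC)C=O | intermediate
17 | (4R,5R,6S)-6-{[(tert-butyldimethylsilyl)oxy]methyl}-4,7-dimethyl-4,5-bis[(triethylsilyl)oxy]octa-1,7-dien-3-ol (C3 epimers) | CC(C)(C)[Si](C)(C)OC[C@H](C(C)=C)[C@@H](O[Si](CC)(CC)CC)[C@](C)(O[Si](CC)(CC)CC)C(O)C=C | intermediate
18 | (4R,5R,6S)-6-{[(tert-butyldimethylsilyl)oxy]methyl}-7-(chloromethyl)-4-methyl-4,5-bis[(triethylsilyl)oxy]octa-1,7-dien-3-ol (C3 epimers) | CC(C)(C)[Si](C)(C)OC[C@H](C(=C)CCl)[C@@H](O[Si](CC)(CC)CC)[C@](C)(O[Si](CC)(CC)CC)C(O)C=C | intermediate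
19 | (2R,3R,4R)-1-[(4-methoxybenzyl)oxy]-2,4-dimethyl-2-[(triethylsilyl)oxy]hex-5-en-3-ol | C=C[C@@H](C)[C@@H](O)[C@](C)(O[Si](CC)(CC)CC)COCc1ccc(OC)cc1 | intermediate
20 | (3R,4R,5R)-6-[(4-methoxybenzyl)oxy]-3,5-dimethyl-4,5-bis[(triethylsilyl)oxy]hex-1-ene | C=C[C@@H](C)[C@@H](O[Si](CC)(CC)CC)[C@](C)(O[Si](CC)(CC)CC)COCc1ccc(OC)cc1 | intermediate
21 | (2R,3R,4R)-2,4-dimethyl-2,3-bis[(triethylsilyl)oxy]hexan-1-ol | CC[C@@H](C)[C@@H](O[Si](CC)(CC)CC)[C@](C)(O[Si](CC)(CC)CC)CO | intermediate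
22 | (2S,3R,4R)-2,4-dimethyl-2,3-bis[(triethylsilyl)oxy]hexanal | CC[C@@H](C)[C@@H](O[Si](CC)(CC)CC)[C@](C)(O[Si](CC)(CC)CC)C=O | intermediate
23 | ethyl (2E,4R,5R,6R)-4,6-dimethyl-4,5-bis[(triethylsilyl)oxy]oct-2-enoate | CC[C@@H](C)[C@@H](O[Si](CC)(CC)CC)[C@](C)(O[Si](CC)(CC)CC)/C=C/C(=O)OCC | intermediate
24 | (2E,4R,5R,6R)-4,6-dimethyl-4,5-bis[(triethylsilyl)oxy]oct-2-en-1-ol | CC[C@@H](C)[C@@H](O[Si](CC)(CC)CC)[C@](C)(O[Si](CC)(CC)CC)/C=C/CO | intermediate
25 | (2E,4R,5R,6R)-4,6-dimethyl-4,5-bis[(triethylsilyl)oxy]oct-2-enal | CC[C@@H](C)[C@@H](O[Si](CC)(CC)CC)[C@](C)(O[Si](CC)(CC)CC)/C=C/C=O | intermediate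
26 | allylchromium dichloride of 18 (CH2Cl replaced by CH2CrCl2) | CC(C)(C)[Si](C)(C)OC[C@H](C(=C)C[Cr](Cl)Cl)[C@@H](O[Si](CC)(CC)CC)[C@](C)(O[Si](CC)(CC)CC)C(O)C=C | intermediate (not isolated)
27 | (4R,5R,6S,10E,12R,13R,14R)-6-{[(tert-butyldimethylsilyl)oxy]methyl}-4,12,14-trimethyl-7-methylidene-4,5,12,13-tetrakis[(triethylsilyl)oxy]hexadeca-1,10-diene-3,9-diol (C3/C9 epimers) | CC[C@@H](C)[C@@H](O[Si](CC)(CC)CC)[C@](C)(O[Si](CC)(CC)CC)/C=C/C(O)CC(=C)[C@@H](CO[Si](C)(C)C(C)(C)C)[C@@H](O[Si](CC)(CC)CC)[C@](C)(O[Si](CC)(CC)CC)C(O)C=C | intermediate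
28 | (4S,5R,6R)-4-{[(tert-butyldimethylsilyl)oxy]methyl}-3-[(3E,5R,6R,7R)-2-hydroxy-5,7-dimethyl-5,6-bis[(triethylsilyl)oxy]non-3-en-1-yl]-6-methyl-5,6-bis[(triethylsilyl)oxy]cyclohex-2-en-1-ol (carbinol epimers) | CC[C@@H](C)[C@@H](O[Si](CC)(CC)CC)[C@](C)(O[Si](CC)(CC)CC)/C=C/C(O)CC1=CC(O)[C@@](C)(O[Si](CC)(CC)CC)[C@H](O[Si](CC)(CC)CC)[C@@H]1CO[Si](C)(C)C(C)(C)C | intermediate
29 | (4S,5R,6S)-4-{[(tert-butyldimethylsilyl)oxy]methyl}-3-[(3E,5R,6R,7R)-5,7-dimethyl-2-oxo-5,6-bis[(triethylsilyl)oxy]non-3-en-1-yl]-6-methyl-5,6-bis[(triethylsilyl)oxy]cyclohex-2-en-1-one | CC[C@@H](C)[C@@H](O[Si](CC)(CC)CC)[C@](C)(O[Si](CC)(CC)CC)/C=C/C(=O)CC1=CC(=O)[C@@](C)(O[Si](CC)(CC)CC)[C@H](O[Si](CC)(CC)CC)[C@@H]1CO[Si](C)(C)C(C)(C)C | intermediate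
30 | (4S,5R,6S)-3-[(3E,5R,6R,7R)-5,6-dihydroxy-5,7-dimethyl-2-oxonon-3-en-1-yl]-5,6-dihydroxy-4-(hydroxymethyl)-6-methylcyclohex-2-en-1-one | CC[C@@H](C)[C@@H](O)[C@](C)(O)/C=C/C(=O)CC1=CC(=O)[C@@](C)(O)[C@H](O)[C@@H]1CO | intermediate (not isolated)
31 | (7S,8R,8aS)-3-[(1E,3R,4R,5R)-3,4-dihydroxy-3,5-dimethylhept-1-en-1-yl]-3,7,8-trihydroxy-7-methyl-3,4,8,8a-tetrahydro-1H-isochromen-6(7H)-one (C3 epimers) | CC[C@@H](C)[C@@H](O)[C@](C)(O)/C=C/C1(O)CC2=CC(=O)[C@@](C)(O)[C@H](O)[C@@H]2CO1 | intermediate (not isolated)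
32 | (7S,8R,8aS)-3-[(1E,3R,4R,5R)-3,4-dihydroxy-3,5-dimethylhept-1-en-1-yl]-7,8-dihydroxy-7-methyl-8,8a-dihydro-1H-isochromen-6(7H)-one | CC[C@@H](C)[C@@H](O)[C@](C)(O)/C=C/C1=CC2=CC(=O)[C@@](C)(O)[C@H](O)[C@@H]2CO1 | target

**Totals**
Total step count: 24. Longest linear sequence: 16 steps (1–4, 6–13, 21–24); the side-chain branch (14–20) joins at step 21.

**Three steps most likely to fail, each with a fallback**

Step 13 (ene-chlorination next to a free allylic alcohol and a second alkene; over-oxidation or chloro-etherification could compete). The fallback sets out from 17. The allylic methyl group is oxidised with SeO2 (cat.)/t-BuOOH in CH2Cl2 to the primary allylic alcohol (4R,5R,6S)-6-{[(tert-butyldimethylsilyl)oxy]methyl}-7-(hydroxymethyl)-4-methyl-4,5-bis[(triethylsilyl)oxy]octa-1,7-dien-3-ol F1. Its unhindered primary hydroxyl is then converted selectively (CBr4, PPh3, 2,6-lutidine, CH2Cl2, −30 °C) into the bromide (4R,5R,6S)-7-(bromomethyl)-6-{[(tert-butyldimethylsilyl)oxy]methyl}-4-methyl-4,5-bis[(triethylsilyl)oxy]octa-1,7-dien-3-ol F2. F2 is coupled with 25 under the CrCl2 conditions of step 21, and the route is rejoined at 27.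

Step 21 (fragment union with a hindered 2-substituted allylic chloride; slow chromium insertion or reduction of the enal could lower the yield). The fallback sets out from 18. The chloride is turned into the isolable allylboronate (4R,5R,6S)-6-{[(tert-butyldimethylsilyl)oxy]methyl}-4-methyl-7-[(4,4,5,5-tetramethyl-1,3,2-dioxaborolan-2-yl)methyl]-4,5-bis[(triethylsilyl)oxy]octa-1,7-dien-3-ol F3 (B2pin2, Pd2(dba)3 cat., DMSO, 50 °C). F3 adds to 25 without any metal reductant through a closed six-membered transition state (toluene, rt, then aqueous work-up), and the route is rejoined at 27.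

Step 24 (the silylated enedione must lose five silyl groups and cyclise without harming the tertiary allylic alcohol or the vinylogous ester). The fallback sets out from 28, before the oxidation. All silyl groups are removed first (Bu4NF/AcOH, THF) to give the heptaol (4S,5R,6R)-3-[(3E,5R,6R,7R)-2,5,6-trihydroxy-5,7-dimethylnon-3-en-1-yl]-4-(hydroxymethyl)-6-methylcyclohex-2-ene-1,5,6-triol F4. Only its two allylic carbinols are then oxidised with MnO2 (acetone/CH2Cl2); the resulting 30 closes through 31 in the same flask, and the route is rejoined at 32.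

**Further compounds**
F1 | step 13 | (4R,5R,6S)-6-{[(tert-butyldimethylsilyl)oxy]methyl}-7-(hydroxymethyl)-4-methyl-4,5-bis[(triethylsilyl)oxy]octa-1,7-dien-3-ol (C3 epimers) | CC(C)(C)[Si](C)(C)OC[C@H](C(=C)CO)[C@@H](O[Si](CC)(CC)CC)[C@](C)(O[Si](CC)(CC)CC)C(O)C=C
F2 | step 13 | (4R,5R,6S)-7-(bromomethyl)-6-{[(tert-butyldimethylsilyl)oxy]methyl}-4-methyl-4,5-bis[(triethylsilyl)oxy]octa-1,7-dien-3-ol (C3 epimers) | CC(C)(C)[Si](C)(C)OC[C@H](C(=C)CBr)[C@@H](O[Si](CC)(CC)CC)[C@](C)(O[Si](CC)(CC)CC)C(O)C=C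
F3 | step 21 | (4R,5R,6S)-6-{[(tert-butyldimethylsilyl)oxy]methyl}-4-methyl-7-[(4,4,5,5-tetramethyl-1,3,2-dioxaborolan-2-yl)methyl]-4,5-bis[(triethylsilyl)oxy]octa-1,7-dien-3-ol (C3 epimers) | CC(C)(C)[Si](C)(C)OC[C@H](C(=C)CB1OC(C)(C)C(C)(C)O1)[C@@H](O[Si](CC)(CC)CC)[C@](C)(O[Si](CC)(CC)CC)C(O)C=C
F4 | step 24 | (4S,5R,6R)-3-[(3E,5R,6R,7R)-2,5,6-trihydroxy-5,7-dimethylnon-3-en-1-yl]-4-(hydroxymethyl)-6-methylcyclohex-2-ene-1,5,6-triol (carbinol epimers) | CC[C@@H](C)[C@@H](O)[C@](C)(O)/C=C/C(O)CC1=CC(O)[C@@](C)(O)[C@H](O)[C@@H]1CO
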